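The route rests on cutting the N1–C2 imide bond of the pyrrolidine-2,4-dione ring. C2, C3 and the 3-acetyl group are treated as a masked acetyl(acyl)ketene, stored in a 2,2,6-trimethyl-1,3-dioxin-4-one that is acylated at its 5-position by the D-leucine-derived ketone (future C4). N1 already carries the (E)-dodec-2-enoyl chain and sits next to the (R)-configured C5 of the target. Heating this 5-acyl dioxinone should expel acetone, and the amide N–H should add to the ketene carbon and close the five-membered ring. Ring, imide, acetyl group and enol thus arrive in one base-free operation that spares the epimerisable C5–H.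

Key step: step 6

Assumption: D-leucinol, the commercial reduction product of D-leucine, is bought, so no reduction step is needed. The target is written as its C4 enol, one of the rapidly interconverting enol forms of a 3-acyl pyrrolidine-2,4-dione.

Step 1
Reactants: 1 D-leucinol [(R)-2-amino-4-methylpentan-1-ol]; 2 (E)-dodec-2-enoic acid
Product: 3 (R,E)-N-(1-hydroxy-4-methylpentan-2-yl)dodec-2-enamide
Conditions: DIC, HOBt, CH2Cl2, 0 °C → rt
Reagents that add atoms: none
Why: Carbodiimide/HOBt amide coupling, in which the primary amine should outcompete the primary hydroxyl for the active ester and the stereocentre is not touched.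

Step 2
Reactants: 3 (R,E)-N-(1-hydroxy-4-methylpentan-2-yl)dodec-2-enamide
Product: 4 (R,E)-N-(4-methyl-1-oxopentan-2-yl)dodec-2-enamide
Conditions: Dess–Martin periodinane, wet CH2Cl2, 0 °C → rt; cold Na2S2O3/NaHCO3 wash; crude aldehyde used at once
Reagents that add atoms: none
Why: Dess–Martin oxidation of a primary alcohol under neutral, non-basic conditions, with the aldehyde not chromatographed or stored so that its α-stereocentre should keep its configuration.

Step 3
Reactants: 5 2,2,6-trimethyl-4H-1,3-dioxin-4-one
Product: 6 5-iodo-2,2,6-trimethyl-4H-1,3-dioxin-4-one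
Conditions: NIS, AcOH, rt, dark
Reagents that add atoms: N-iodosuccinimide, O=C1CCC(=O)N1I
Why: Electrophilic iodination of the push–pull enol ether at its nucleophilic 5-position, the carbon α to the ring carbonyl.

Step 4
Reactants: 6 5-iodo-2,2,6-trimethyl-4H-1,3-dioxin-4-one; 4 (R,E)-N-(4-methyl-1-oxopentan-2-yl)dodec-2-enamide
Product: 8 (E)-N-[(2R)-1-hydroxy-4-methyl-1-(2,2,6-trimethyl-4-oxo-4H-1,3-dioxin-5-yl)pentan-2-yl]dodec-2-enamide (both configurations at the carbinol carbon), via 5-chloromagnesio dioxinone 7 (not isolated)
Conditions: 6 (2.5 equiv), iPrMgCl (2.4 equiv), THF, −30 °C; then 4, −30 → −10 °C; aq. NH4Cl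
Reagents that add atoms: none
Why: Iodine–magnesium exchange should give a carbonyl-chelated alkenylmagnesium that survives at −30 °C and adds 1,2 to the aldehyde (Grignard addition), one equivalent being spent on the amide N–H, whose magnesium amidate shields the neighbouring C–H from enolisation; the carbinol centre forms without control and is erased in step 5.

Step 5
Reactants: 8 (E)-N-[(2R)-1-hydroxy-4-methyl-1-(2,2,6-trimethyl-4-oxo-4H-1,3-dioxin-5-yl)pentan-2-yl]dodec-2-enamide
Product: 9 (R,E)-N-[4-methyl-1-oxo-1-(2,2,6-trimethyl-4-oxo-4H-1,3-dioxin-5-yl)pentan-2-yl]dodec-2-enamide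
Conditions: Dess–Martin periodinane, CH2Cl2, 0 °C → rt; brief Na2S2O3/NaHCO3 wash; fast filtration through silica
Reagents that add atoms: none
Why: Dess–Martin oxidation of the secondary, allylic-type alcohol under neutral conditions should converge both carbinol epimers on one ketone without touching the C–H between ketone and nitrogen.

Step 6
Reactants: 9 (R,E)-N-[4-methyl-1-oxo-1-(2,2,6-trimethyl-4-oxo-4H-1,3-dioxin-5-yl)pentan-2-yl]dodec-2-enamide
Product: 11 reutericyclin C [(R,E)-3-acetyl-1-(dodec-2-enoyl)-4-hydroxy-5-(2-methylpropyl)-1,5-dihydro-2H-pyrrol-2-one], via acetyl(acyl)ketene 10 (not isolated)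
Conditions: dry PhMe, 110 °C, 9 added slowly by syringe pump to a final ≤0.005 M, N2 sweep to carry off acetone; product purified on reversed phase with acidic eluent
Reagents that add atoms: none
Why: At 110 °C the dioxinone should undergo a retro-hetero-Diels–Alder reaction that expels acetone and unveils ketene 10, in which the ketene carbon is the future C2 and its neighbour (future C3) carries both the acetyl group and the leucyl ketone (future C4); the amide N–H then adds across the ketene C=O and tautomerisation gives the chelated 3-acyl enol. The closest known reaction types are the thermal release of acylketenes from 1,3-dioxin-4-ones with N–H capture and the closure of N-protected aminoacyl Meldrum's acids to pyrrolidine-2,4-diones. The one ring formed, the five-membered lactam, closes by 5-exo-dig attack of N1 on the sp carbon of the ketene in the plane of its substituents, which creates the N1–C2 bond. No stereocentre is created: the (R)-centre at C5 comes from 1 and should survive because the medium holds no base and the C5–H is never deprotonated. The step needs intramolecular N-acylation to outrun ketene dimerisation, hydration and O-acylation of product enol, which the short tether, slow addition into dilute dry toluene and removal of acetone should secure; attack by the amide oxygen would need a seven-membered ring, and re-addition of acetone across either acyl group only regenerates a dioxinone that feeds the same ketene.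

Compound list
1 | D-leucinol, (R)-2-amino-4-methylpentan-1-ol | N[C@H](CC(C)C)CO | starting material
2 | (E)-dodec-2-enoic acid | CCCCCCCCC/C=C/C(=O)O | starting material
3 | (R,E)-N-(1-hydroxy-4-methylpentan-2-yl)dodec-2-enamide | CCCCCCCCC/C=C/C(=O)N[C@H](CC(C)C)CO | intermediate
4 | (R,E)-N-(4-methyl-1-oxopentan-2-yl)dodec-2-enamide | CCCCCCCCC/C=C/C(=O)N[C@H](CC(C)C)C=O | intermediate
5 | 2,2,6-trimethyl-4H-1,3-dioxin-4-one | CC1=CC(=O)OC(C)(C)O1 | starting material
6 | 5-iodo-2,2,6-trimethyl-4H-1,3-dioxin-4-one | CC1=C(I)C(=O)OC(C)(C)O1 | intermediate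
7 | 5-(chloromagnesio)-2,2,6-trimethyl-4H-1,3-dioxin-4-one | CC1=C([Mg]Cl)C(=O)OC(C)(C)O1 | intermediate (not isolated)
8 | (E)-N-[(2R)-1-hydroxy-4-methyl-1-(2,2,6-trimethyl-4-oxo-4H-1,3-dioxin-5-yl)pentan-2-yl]dodec-2-enamide, both carbinol epimers | CCCCCCCCC/C=C/C(=O)N[C@H](CC(C)C)C(O)C1=C(C)OC(C)(C)OC1=O | intermediate
9 | (R,E)-N-[4-methyl-1-oxo-1-(2,2,6-trimethyl-4-oxo-4H-1,3-dioxin-5-yl)pentan-2-yl]dodec-2-enamide | CCCCCCCCC/C=C/C(=O)N[C@H](CC(C)C)C(=O)C1=C(C)OC(C)(C)OC1=O | intermediate
10 | (R,E)-N-(2-acetyl-6-methyl-1,3-dioxohept-1-en-4-yl)dodec-2-enamide, the acetyl(acyl)ketene | CCCCCCCCC/C=C/C(=O)N[C@H](CC(C)C)C(=O)C(=C=O)C(C)=O | intermediate (not isolated)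
11 | reutericyclin C, (R,E)-3-acetyl-1-(dodec-2-enoyl)-4-hydroxy-5-(2-methylpropyl)-1,5-dihydro-2H-pyrrol-2-one | CCCCCCCCC/C=C/C(=O)N1C(=O)C(C(C)=O)=C(O)[C@H]1CC(C)C | target

Total step count: 6.
Longest linear sequence: 5 steps (steps 1, 2, 4, 5 and 6, from 1); step 3 supplies the iodide.

Steps most likely to fail

Step 6. The weakly nucleophilic amide nitrogen may close the ring more slowly than the ketene dimerises, picks up traces of water with loss of CO2, or acylates the enol of product already formed; long heating could also erode the configuration at C5. The fallback sets out from 5, also uses 2, and comes back to the route at 11. It builds the ring by a Lacey–Dieckmann sequence and attaches the N-acyl chain last. Heating 5 with purchased methyl D-leucinate F1 in toluene at 110 °C should give methyl N-(3-oxobutanoyl)-D-leucinate F2 through capture of acetylketene by the amine. Short treatment of F2 with KOtBu in tBuOH at room temperature, followed by an acidic quench, should close it to (R)-3-acetyl-4-hydroxy-5-(2-methylpropyl)-1,5-dihydro-2H-pyrrol-2-one F3. Acid 2 is turned into (E)-dodec-2-enoyl chloride F4 with oxalyl chloride and catalytic DMF. F3 is deprotonated twice with n-BuLi in THF at −78 °C and acylated on nitrogen with F4, which should give 11 after acidic work-up.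

Step 4. The basic alkenylmagnesium may enolise the aldehyde, with loss of configuration at its α-carbon, or be quenched by the N–H faster than it adds, so that conversion stays low. The fallback sets out from 6 and 4 and comes back at 8. It is a Nozaki–Hiyama–Kishi coupling run in Barbier mode, with excess CrCl2 and catalytic NiCl2 in DMF/THF at room temperature. No organometallic is pre-formed, the chromium-bound alkenyl species is not basic, it tolerates the free amide N–H and it should add only to the aldehyde, so no sacrificial equivalent is needed. No new compound is isolated on this way.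

Step 2. The N-acyl α-amino aldehyde may lose configuration by enolisation during oxidation, work-up or standing. The fallback sets out from 1 and comes back at 8. It carries nitrogen as a carbamate through the aldehyde stage and adds the enoyl chain afterwards. Boc2O in CH2Cl2 should convert 1 into tert-butyl (R)-(1-hydroxy-4-methylpentan-2-yl)carbamate F5. Dess–Martin oxidation of F5 should give tert-butyl (R)-(4-methyl-1-oxopentan-2-yl)carbamate F6, which is used fresh. Addition of 7 under the conditions of step 4 should give tert-butyl [(2R)-1-hydroxy-4-methyl-1-(2,2,6-trimethyl-4-oxo-4H-1,3-dioxin-5-yl)pentan-2-yl]carbamate F7. TFA in CH2Cl2 at 0 °C should free 5-[(2R)-2-amino-1-hydroxy-4-methylpentyl]-2,2,6-trimethyl-4H-1,3-dioxin-4-one F8, which is kept as its trifluoroacetate salt. F8 is then acylated at 0 °C with 2 pre-activated by DIC/HOBt, with iPr2NEt added last so that the free amine meets the active ester before it can attack the ring carbonyl; this should give 8.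

Further compounds
F1 | step 6 | methyl D-leucinate (purchased) | N[C@H](CC(C)C)C(=O)OC
F2 | step 6 | methyl N-(3-oxobutanoyl)-D-leucinate | CC(=O)CC(=O)N[C@H](CC(C)C)C(=O)OC
F3 | step 6 | (R)-3-acetyl-4-hydroxy-5-(2-methylpropyl)-1,5-dihydro-2H-pyrrol-2-one | CC(=O)C1=C(O)[C@@H](CC(C)C)NC1=O
F4 | step 6 | (E)-dodec-2-enoyl chloride | CCCCCCCCC/C=C/C(=O)Cl
F0 | step 4 | none | none
F5 | step 2 | tert-butyl (R)-(1-hydroxy-4-methylpentan-2-yl)carbamate | CC(C)(C)OC(=O)N[C@H](CC(C)C)CO
F6 | step 2 | tert-butyl (R)-(4-methyl-1-oxopentan-2-yl)carbamate | CC(C)(C)OC(=O)N[C@H](CC(C)C)C=O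
F7 | step 2 | tert-butyl [(2R)-1-hydroxy-4-methyl-1-(2,2,6-trimethyl-4-oxo-4H-1,3-dioxin-5-yl)pentan-2-yl]carbamate, both carbinol epimers | CC(C)(C)OC(=O)N[C@H](CC(C)C)C(O)C1=C(C)OC(C)(C)OC1=O
F8 | step 2 | 5-[(2R)-2-amino-1-hydroxy-4-methylpentyl]-2,2,6-trimethyl-4H-1,3-dioxin-4-one, both carbinol epimers | N[C@H](CC(C)C)C(O)C1=C(C)OC(C)(C)OC1=O
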